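**Retrosynthetic overview**

1. Target ⇐ Appel inversion of an axial ring-A alcohol and fluoride deprotection ⇐ tetracyclic norbornanone; the exo isopropyl comes from an exo-selective decarboxylative alkenylation, the exo carbinol from endo-face hydride reduction.
2. Key disconnection: the two-carbon bridge of the norbornane (ring C) ⇐ intermolecular Michael addition of the cross-conjugated dienolate of a tricyclic A/B/D cyclopentenone to allyl acrylate, then ring-closing Michael addition.
3. Ring D cyclopentenone ⇐ aldol condensation of a 1,4-diketone ⇐ Wacker oxidation of an allyl group installed by conjugate allylation of a decalin ene-dione; the ring-A tertiary carbinol ⇐ methyl addition to the ene-dione-derived ketone.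
4. Decalin ene-dione ⇐ (S)-Wieland–Miescher ketone ⇐ Michael addition and proline aldol of 2-methylcyclohexane-1,3-dione with methyl vinyl ketone.
5. Ring order: A (from the dione) → B (step 2) → D (step 11) → C (step 12).

Atom labels used below (my own): ring A = C1(Br)–C2–C3–C4(OH)(C20H3)–C5–C10(C19H3); ring B = C5–C6–C7–C8–C9–C10; ring D = C6–C7–C11–C12(OH)–C13; ring C = C6–C7–C15(iPr)–C14–C13; C16–C18 = isopropyl; β = the face of C19 on the decalin; exo = toward the one-carbon bridge C6 of the norbornane.

**Step 1**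
Reactants: 1 2-methylcyclohexane-1,3-dione; 2 but-3-en-2-one
Product: 3 2-methyl-2-(3-oxobutyl)cyclohexane-1,3-dione
Conditions: AcOH (cat.), hydroquinone (cat.), H2O, 75 °C
Reagents that add atoms: none
Why: Michael addition of the doubly stabilised dione enolate to the vinyl ketone gives only C-alkylation at C10 and creates no stereocentre (C10 is still prochiral).

**Step 2**
Reactants: 3 2-methyl-2-(3-oxobutyl)cyclohexane-1,3-dione
Product: 5 (S)-Wieland–Miescher ketone, via cis-fused ketol 4 (not isolated)
Conditions: L-proline (5 mol %), DMSO, 35 °C; recrystallisation (>99% ee)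
Reagents that add atoms: none
Why: Hajos–Parrish–Eder–Sauer–Wiechert reaction, in which the L-proline enamine of the side-chain ketone attacks one enantiotopic ring carbonyl through a hydrogen-bonded chair transition state (aldol, then dehydration) and sets C10 as S.

**Step 3**
Reactants: 5 (S)-Wieland–Miescher ketone
Product: 6 (4aS,5S)-5-hydroxy-4a-methyl-4,4a,5,6,7,8-hexahydronaphthalen-2(3H)-one
Conditions: NaBH4 (0.3 equiv), EtOH, −10 °C
Reagents that add atoms: none
Why: Chemoselective borohydride reduction of the saturated C1 ketone (more electrophilic than the enone), with axial hydride attack anti to the angular methyl giving the equatorial 1β-alcohol.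

**Step 4**
Reactants: 6 (4aS,5S)-5-hydroxy-4a-methyl-4,4a,5,6,7,8-hexahydronaphthalen-2(3H)-one
Product: 7 (4aS,5S)-5-benzyloxy-4a-methyl-4,4a,5,6,7,8-hexahydronaphthalen-2(3H)-one
Conditions: benzyl 2,2,2-trichloroacetimidate, TfOH (5 mol %), CH2Cl2/cyclohexane, 0 → 25 °C
Reagents that add atoms: benzyl 2,2,2-trichloroacetimidate, N=C(OCc1ccccc1)C(Cl)(Cl)Cl
Why: Acid-catalysed imidate O-benzylation needs no base, so the enone is not enolised, and the benzyl ether then survives every step up to the hydrogenation in step 18 (no stereocentre is touched).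

**Step 5**
Reactants: 7 (4aS,5S)-5-benzyloxy-4a-methyl-4,4a,5,6,7,8-hexahydronaphthalen-2(3H)-one
Product: 9 1β-benzyloxy-10β-methyldecal-5-ene-4,7-dione, via pyrrolidine dienamine 8 (not isolated)
Conditions: pyrrolidine, PhH, reflux (−H2O); then O2 (1 atm), Cu(OAc)2 (5 mol %), PhH/MeOH, 25 °C; aq. AcOH
Reagents that add atoms: dioxygen, O=O
Why: Dienamine autoxidation (classical steroid 4-ene-3-one → 4-ene-3,6-dione chemistry), in which the heteroannular dienamine takes up O2 at its terminal γ-carbon C4 and hydrolysis returns the C7 carbonyl.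

**Step 6**
Reactants: 9 1β-benzyloxy-10β-methyldecal-5-ene-4,7-dione; 10 allyltrimethylsilane
Product: 11 6α-allyl-1β-benzyloxy-10β-methyl-5α-decalin-4,7-dione
Conditions: TiCl4 (1.2 equiv), CH2Cl2, −78 °C; H2O; then K2CO3 (cat.), MeOH, 25 °C
Reagents that add atoms: none
Why: Hosomi–Sakurai conjugate allylation at C6, the only unsubstituted β-carbon of the TiCl4-activated ene-dione; C5 and C6 are then both α to a carbonyl and equilibrate to the trans-decalin (5α-H) with the 6α-allyl equatorial, since an axial allyl would be syn-axial to C19.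

**Step 7**
Reactants: 11 6α-allyl-1β-benzyloxy-10β-methyl-5α-decalin-4,7-dione
Product: 12 6α-allyl-1β-benzyloxy-7β-hydroxy-10β-methyl-5α-decalin-4-one
Conditions: NaBH4 (0.35 equiv), MeOH/CH2Cl2, −78 → −40 °C
Reagents that add atoms: none
Why: Chemoselective hydride reduction: NaBH4 attacks the C7 ketone axially from the open α face, whereas axial attack on the C4 ketone is blocked by the syn-axial C19 methyl (the 3-keto over 6-keto selectivity of steroid 3,6-diones), giving the equatorial 7β-alcohol as a temporary mask.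

**Step 8**
Reactants: 12 6α-allyl-1β-benzyloxy-7β-hydroxy-10β-methyl-5α-decalin-4-one; 13 methylmagnesium bromide
Product: 14 6α-allyl-1β-benzyloxy-4α,10β-dimethyl-5α-decalin-4β,7β-diol
Conditions: CeCl3 (anhydrous, 3.5 equiv), 13 (3.5 equiv), THF, −78 → 0 °C; H2O
Reagents that add atoms: none
Why: Imamoto organocerium 1,2-addition suppresses enolisation of the hindered C4 ketone, and methyl enters from the equatorial α side because the axial β trajectory is blocked by the syn-axial C19 methyl, setting the 4β-OH/4α-CH3 carbinol.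

**Step 9**
Reactants: 14 6α-allyl-1β-benzyloxy-4α,10β-dimethyl-5α-decalin-4β,7β-diol
Product: 15 6α-allyl-1β-benzyloxy-4β-hydroxy-4α,10β-dimethyl-5α-decalin-7-one
Conditions: Dess–Martin periodinane, CH2Cl2, 25 °C
Reagents that add atoms: none
Why: Dess–Martin oxidation converts only the secondary C7 alcohol back into the ketone, since the tertiary C4 alcohol cannot be oxidised and the alkene and benzyl ether are inert.

**Step 10**
Reactants: 15 6α-allyl-1β-benzyloxy-4β-hydroxy-4α,10β-dimethyl-5α-decalin-7-one
Product: 16 1β-benzyloxy-4β-hydroxy-4α,10β-dimethyl-6α-(2-oxopropyl)-5α-decalin-7-one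
Conditions: PdCl2 (10 mol %), CuCl, O2 (1 atm), DMF/H2O 7:1, 25 °C
Reagents that add atoms: water, O
Why: Tsuji–Wacker oxidation gives the methyl ketone by Markovnikov hydroxypalladation of the terminal alkene; the product may sit partly as its cyclic hemiketal with the C4 hydroxyl, which opens again under the base of step 11.

**Step 11**
Reactants: 16 1β-benzyloxy-4β-hydroxy-4α,10β-dimethyl-6α-(2-oxopropyl)-5α-decalin-7-one
Product: 17 tricyclic enone of rings A/B/D (C12 ketone; C7=C11; 5α-H; 6β-H; 1β-OBn; 4β-OH)
Conditions: KOH (2 M), MeOH, 65 °C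
Reagents that add atoms: none
Why: Intramolecular aldol condensation of the 1,4-diketone (C11 enolate onto the C7 carbonyl, then dehydration) has the fused cyclopentenone as its only conjugated outlet, and C6 equilibrates to the equatorial ring bond (6β-H, trans to 5α-H).

**Step 12**
Reactants: 17 tricyclic enone of rings A/B/D; 18 allyl acrylate
Product: 20 tetracyclic keto ester (allyl 15-endo-carboxylate; C12 ketone), via mono-Michael adduct 19 (not isolated)
Conditions: LiN(iPr)2 (2.2 equiv), THF, −78 °C; 18, −78 → 0 °C; AcOH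
Reagents that add atoms: none
Why: Michael–Michael annulation: the kinetic cross-conjugated dienolate (C13) adds to the acrylate on the face opposite C5, and the ester enolate then closes onto the enone carbon C7 on the same face (ester enolate → ketone enolate), setting C13 and the quaternary C7 with C5 anti to the new bridge; the C15 ester configuration (mainly endo) is irrelevant because C15 is planarised in step 15.

**Step 13**
Reactants: 20 tetracyclic keto ester
Product: 21 tetracyclic keto acid (15-endo-CO2H; C12 ketone)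
Conditions: Pd(PPh3)4 (5 mol %), morpholine, THF, 25 °C
Reagents that add atoms: none
Why: Tsuji–Trost deallylation with zerovalent palladium and morpholine as allyl acceptor frees the hindered acid under neutral conditions, so the δ-keto ester cannot undergo retro-Michael opening and the benzyl ether is untouched.

**Step 14**
Reactants: 21 tetracyclic keto acid
Product: 22 N-acyloxyphthalimide of acid 21
Conditions: N-hydroxyphthalimide, N,N′-diisopropylcarbodiimide, DMAP (10 mol %), CH2Cl2, 25 °C
Reagents that add atoms: N-hydroxyphthalimide, ON1C(=O)c2ccccc2C1=O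
Why: Carbodiimide esterification gives the redox-active ester, and the hindered tertiary alcohol does not acylate.

**Step 15**
Reactants: 22 N-acyloxyphthalimide of acid 21; 23 isopropenylmagnesium bromide
Product: 24 15-exo-isopropenyl tetracyclic C12 ketone
Conditions: 23 + ZnCl2, THF, 0 °C; then 22, Ni(acac)2 (10 mol %), 2,2′-bipyridine (10 mol %), THF/DMF, 25 °C
Reagents that add atoms: none
Why: Nickel-catalysed decarboxylative alkenylation (Negishi-type coupling of a redox-active ester): electron transfer releases CO2 and a C15 radical that nickel captures on the exo face of the norbornane, so both C15 epimers converge on the exo-isopropenyl product, and the ketone, free alcohol and benzyl ether tolerate the alkenylzinc.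

**Step 16**
Reactants: 24 15-exo-isopropenyl tetracyclic C12 ketone
Product: 25 15-exo-isopropenyl tetracyclic 4β,12-exo-diol (1β-OBn)
Conditions: LiBH(sec-Bu)3 (3 equiv), THF, −78 °C; H2O
Reagents that add atoms: none
Why: Bulky-hydride reduction: the exo face of the C12 ketone is covered by C5 on the one-carbon bridge (like the syn-methyl of camphor), so hydride adds from the endo face and gives the exo alcohol (isoborneol-type selectivity).

**Step 17**
Reactants: 25 15-exo-isopropenyl tetracyclic 4β,12-exo-diol
Product: 26 4,12-bis(triethylsilyl) ether of 25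
Conditions: Et3SiOTf (3 equiv), 2,6-lutidine, CH2Cl2, −78 → 25 °C
Reagents that add atoms: triethylsilyl trifluoromethanesulfonate, CC[Si](CC)(CC)OS(=O)(=O)C(F)(F)F
Why: Silyl triflate protection masks both the secondary C12 and the hindered tertiary C4 alcohol, so that only the C1 oxygen is free after step 18 and no hydroxyl can interfere with the bromination.

**Step 18**
Reactants: 26 4,12-bis(triethylsilyl) ether of 25
Product: 27 15-exo-isopropyl 1β-alcohol (4,12-bis-OSiEt3)
Conditions: H2 (1 atm), Pd/C (10 wt %), EtOAc, 25 °C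
Reagents that add atoms: none
Why: Heterogeneous hydrogenation saturates the isopropenyl group (no new stereocentre) and hydrogenolyses the benzyl ether in the same operation, while silyl ethers are stable in EtOAc.

**Step 19**
Reactants: 27 15-exo-isopropyl 1β-alcohol
Product: 28 C1 ketone
Conditions: (n-Pr4N)RuO4 (5 mol %), N-methylmorpholine N-oxide, 4 Å MS, CH2Cl2, 25 °C
Reagents that add atoms: none
Why: Ley–Griffith oxidation under neutral conditions converts the only free alcohol into the C1 ketone without cleaving the silyl ethers.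

**Step 20**
Reactants: 28 C1 ketone
Product: 29 1α-alcohol (axial)
Conditions: LiBH(sec-Bu)3, THF, −78 → −40 °C; H2O
Reagents that add atoms: none
Why: Bulky-hydride reduction of the ketone next to quaternary C10: hydride is delivered equatorially because the axial α approach is hindered by the axial hydrogens at C3 and C5, giving the axial 1α-alcohol needed for inversion (as for 3-keto-4,4-dimethyl triterpenoids).

**Step 21**
Reactants: 29 1α-alcohol (axial)
Product: 30 1β-bromide (4,12-bis-OSiEt3)
Conditions: CBr4, PPh3, PhMe, 25 → 60 °C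
Reagents that add atoms: carbon tetrabromide, BrC(Br)(Br)Br
Why: Appel reaction: SN2 displacement of the axial alkoxyphosphonium by bromide proceeds with inversion to the equatorial 1β-bromide (the axial 3α-ol → equatorial 3β-bromide conversion of 4,4-dimethyldecalins), and both other oxygens are silylated and cannot participate.

**Step 22**
Reactants: 30 1β-bromide (4,12-bis-OSiEt3)
Product: 31 CNP0317598.2 (target)
Conditions: HF·pyridine, THF/pyridine, 0 → 25 °C
Reagents that add atoms: none
Why: Fluoride-mediated desilylation with buffered HF·pyridine removes both triethylsilyl groups without elimination or substitution at the equatorial neopentyl bromide, which has no antiperiplanar hydrogen.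

**Compound list**

1 | 2-methylcyclohexane-1,3-dione | CC1C(=O)CCCC1=O | starting material
2 | but-3-en-2-one (methyl vinyl ketone) | CC(=O)C=C | starting material
3 | 2-methyl-2-(3-oxobutyl)cyclohexane-1,3-dione | CC(=O)CCC1(C)C(=O)CCCC1=O | intermediate
4 | cis-fused ketol, 4a-hydroxy-8a-methyloctahydronaphthalene-1,6-dione (OH and CH3 cis) | O=C1C[C@@]2(O)CCCC(=O)[C@@]2(C)CC1 | intermediate (not isolated)
5 | (S)-Wieland–Miescher ketone | O=C1C=C2CCCC(=O)[C@@]2(C)CC1 | intermediate
6 | (4aS,5S)-5-hydroxy-4a-methyl-4,4a,5,6,7,8-hexahydronaphthalen-2(3H)-one | O=C1C=C2CCC[C@H](O)[C@@]2(C)CC1 | intermediate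
7 | (4aS,5S)-5-benzyloxy-4a-methyl-4,4a,5,6,7,8-hexahydronaphthalen-2(3H)-one | O=C1C=C2CCC[C@H](OCc3ccccc3)[C@@]2(C)CC1 | intermediate
8 | pyrrolidine dienamine of 7 (N–C7=C6–C5=C4) | C1CCN(C1)C1=CC2=CCC[C@H](OCc3ccccc3)[C@@]2(C)CC1 | intermediate (not isolated)
9 | 1β-benzyloxy-10β-methyldecal-5-ene-4,7-dione | O=C1C=C2C(=O)CC[C@H](OCc3ccccc3)[C@@]2(C)CC1 | intermediate
10 | allyltrimethylsilane | C=CC[Si](C)(C)C | starting material
11 | 6α-allyl-1β-benzyloxy-10β-methyl-5α-decalin-4,7-dione | C=CC[C@H]1[C@H]2[C@](C)(CCC1=O)[C@@H](OCc3ccccc3)CCC2=O | intermediate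
12 | 6α-allyl-1β-benzyloxy-7β-hydroxy-10β-methyl-5α-decalin-4-one | C=CC[C@H]1[C@H]2[C@](C)(CC[C@@H]1O)[C@@H](OCc3ccccc3)CCC2=O | intermediate
13 | methylmagnesium bromide | C[Mg]Br | starting material
14 | 6α-allyl-1β-benzyloxy-4α,10β-dimethyl-5α-decalin-4β,7β-diol | C=CC[C@H]1[C@H]2[C@](C)(CC[C@@H]1O)[C@@H](OCc3ccccc3)CC[C@@]2(C)O | intermediate
15 | 6α-allyl-1β-benzyloxy-4β-hydroxy-4α,10β-dimethyl-5α-decalin-7-one | C=CC[C@H]1[C@H]2[C@](C)(CCC1=O)[C@@H](OCc3ccccc3)CC[C@@]2(C)O | intermediate
16 | 1β-benzyloxy-4β-hydroxy-4α,10β-dimethyl-6α-(2-oxopropyl)-5α-decalin-7-one | CC(=O)C[C@H]1[C@H]2[C@](C)(CCC1=O)[C@@H](OCc3ccccc3)CC[C@@]2(C)O | intermediate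
17 | tricyclic enone of rings A/B/D (C12 ketone, C7=C11, 5α-H, 6β-H, 1β-OBn, 4β-OH, 4α-CH3) | C1[C@H]2[C@H]3[C@](C)(CCC2=CC1=O)[C@@H](OCc4ccccc4)CC[C@@]3(C)O | intermediate
18 | allyl acrylate | C=CC(=O)OCC=C | starting material
19 | mono-Michael adduct: enone 17 carrying CH2CH2CO2-allyl at C13, anti to C5 | C=CCOC(=O)CC[C@@H]1[C@H]2[C@H]3[C@](C)(CCC2=CC1=O)[C@@H](OCc4ccccc4)CC[C@@]3(C)O | intermediate (not isolated)
20 | tetracyclic keto ester: allyl 15-endo-carboxylate, C12 ketone, 1β-OBn, 4β-OH (C5 anti to the C14–C15 bridge) | C=CCOC(=O)[C@H]1C[C@@H]2[C@H]3[C@H]4[C@](C)(CC[C@@]31CC2=O)[C@@H](OCc5ccccc5)CC[C@@]4(C)O | intermediate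
21 | tetracyclic keto acid (15-endo-CO2H) | OC(=O)[C@H]1C[C@@H]2[C@H]3[C@H]4[C@](C)(CC[C@@]31CC2=O)[C@@H](OCc5ccccc5)CC[C@@]4(C)O | intermediate
22 | N-acyloxyphthalimide (redox-active ester) of 21 | O=C(ON1C(=O)c2ccccc2C1=O)[C@H]1C[C@@H]2[C@H]3[C@H]4[C@](C)(CC[C@@]31CC2=O)[C@@H](OCc5ccccc5)CC[C@@]4(C)O | intermediate
23 | isopropenylmagnesium bromide | C=C(C)[Mg]Br | starting material
24 | 15-exo-isopropenyl tetracyclic C12 ketone (1β-OBn, 4β-OH) | C=C(C)[C@@H]1C[C@@H]2[C@H]3[C@H]4[C@](C)(CC[C@@]31CC2=O)[C@@H](OCc5ccccc5)CC[C@@]4(C)O | intermediate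
25 | 15-exo-isopropenyl 4β,12-exo-diol (1β-OBn) | C=C(C)[C@@H]1C[C@@H]2[C@H]3[C@H]4[C@](C)(CC[C@@]31C[C@H]2O)[C@@H](OCc5ccccc5)CC[C@@]4(C)O | intermediate
26 | 4,12-bis(triethylsilyl) ether of 25 | C=C(C)[C@@H]1C[C@@H]2[C@H]3[C@H]4[C@](C)(CC[C@@]31C[C@H]2O[Si](CC)(CC)CC)[C@@H](OCc5ccccc5)CC[C@@]4(C)O[Si](CC)(CC)CC | intermediate
27 | 15-exo-isopropyl 1β-alcohol, 4,12-bis(triethylsilyl) ether | CC(C)[C@@H]1C[C@@H]2[C@H]3[C@H]4[C@](C)(CC[C@@]31C[C@H]2O[Si](CC)(CC)CC)[C@@H](O)CC[C@@]4(C)O[Si](CC)(CC)CC | intermediate
28 | C1 ketone, 4,12-bis(triethylsilyl) ether | CC(C)[C@@H]1C[C@@H]2[C@H]3[C@H]4[C@](C)(CC[C@@]31C[C@H]2O[Si](CC)(CC)CC)C(=O)CC[C@@]4(C)O[Si](CC)(CC)CC | intermediate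
29 | 1α-alcohol (axial), 4,12-bis(triethylsilyl) ether | CC(C)[C@@H]1C[C@@H]2[C@H]3[C@H]4[C@](C)(CC[C@@]31C[C@H]2O[Si](CC)(CC)CC)[C@H](O)CC[C@@]4(C)O[Si](CC)(CC)CC | intermediate
30 | 1β-bromide (equatorial), 4,12-bis(triethylsilyl) ether | CC(C)[C@@H]1C[C@@H]2[C@H]3[C@H]4[C@](C)(CC[C@@]31C[C@H]2O[Si](CC)(CC)CC)[C@@H](Br)CC[C@@]4(C)O[Si](CC)(CC)CC | intermediate
31 | CNP0317598.2 | CC(C)[C@@H]1C[C@@H]2[C@H]3[C@H]4[C@](C)(CC[C@@]31C[C@H]2O)[C@@H](Br)CC[C@@]4(C)O | target

**Totals**

Total step count: 22. Longest linear sequence: 22 steps (1 and 2 → 31).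

**Three steps most likely to fail, with fallbacks**

Step 12 (Michael–Michael annulation). The ring-closing Michael addition builds a strained norbornanone and may stall at the mono-adduct 19 or revert. The fallback sets out from enone 17 and returns at keto ester 20 by a cycloaddition instead of an anionic cascade. Enone 17 is treated with Me3SiOTf/Et3N (CH2Cl2, 0 °C), which silylates the C4 hydroxyl and gives the cross-conjugated 2-silyloxycyclopentadiene, the bis(trimethylsilyl) siloxydiene F1. F1 is reacted at once with 18 and Me2AlCl at −78 °C in a Diels–Alder reaction (anti to C5, below the temperature at which the diene isomerises by 1,5-hydrogen shift) to give the silyl enol ether cycloadduct F2. Brief 1 M HCl/THF removes both silyl groups and gives 20.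

Step 15 (decarboxylative alkenylation). The C15 radical is secondary and flanked by the quaternary C7, so capture by nickel may be slow and reduction or low exo selectivity may compete. The fallback sets out from acid 21 and returns at 24, bypassing the redox-active ester 22 and the organozinc. Acid 21 is coupled directly with 2-bromopropene under metallaphotoredox conditions (Ir[dF(CF3)ppy]2(dtbbpy)PF6 1 mol %, NiCl2·glyme 10 mol %, 4,4′-di-tert-butyl-2,2′-bipyridine, Cs2CO3, DMF, blue LEDs). Here the radical comes from oxidation of the carboxylate and the partner is an alkenyl halide; the same exo capture gives 24, and this path passes through no new compound F0.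

Step 21 (Appel bromination). The axial, neopentyl alkoxyphosphonium may eliminate to the C1–C2 alkene or trigger a C19 methyl shift instead of substitution. The fallback sets out from ketone 28 (skipping 29) and returns at bromide 30 by making the C–Br bond on sp2 carbon and setting the stereocentre by hydrogen delivery. Ketone 28 with KN(SiMe3)2/PhNTf2 (THF, −78 °C) gives the C1 enol triflate F3. Nickel-catalysed triflate–bromide exchange (Ni(cod)2 10 mol %, LiBr, DMA/THF, 25 °C) gives the C1 alkenyl bromide F4. Hydrogen-atom-transfer hydrogenation (Mn(dpm)3, PhSiH3, t-BuOOH, i-PrOH, 25 °C) then delivers hydrogen to the α-bromo radical on the axial α face, anti to C19, leaving bromine equatorial (1β) as in 30.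

**Further compounds**

F1 | step 12 | bis(trimethylsilyl) siloxydiene (C13=C12(OSiMe3)–C11=C7 diene of 17, C4–OSiMe3) | C=1[C@H]2[C@H]3[C@](C)(CCC2=CC=1O[Si](C)(C)C)[C@@H](OCc4ccccc4)CC[C@@]3(C)O[Si](C)(C)C
F2 | step 12 | silyl enol ether cycloadduct (C11=C12–OSiMe3, allyl 15-endo-carboxylate, C4–OSiMe3) | C=CCOC(=O)[C@H]1C[C@@H]2[C@H]3[C@H]4[C@](C)(CC[C@@]31C=C2O[Si](C)(C)C)[C@@H](OCc5ccccc5)CC[C@@]4(C)O[Si](C)(C)C
F0 | step 15 | none | none
F3 | step 21 | C1 enol triflate (C1=C2) of ketone 28 | CC(C)[C@@H]1C[C@@H]2[C@H]3[C@H]4[C@](C)(CC[C@@]31C[C@H]2O[Si](CC)(CC)CC)C(OS(=O)(=O)C(F)(F)F)=CC[C@@]4(C)O[Si](CC)(CC)CC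
F4 | step 21 | C1 alkenyl bromide (C1=C2) | CC(C)[C@@H]1C[C@@H]2[C@H]3[C@H]4[C@](C)(CC[C@@]31C[C@H]2O[Si](CC)(CC)CC)C(Br)=CC[C@@]4(C)O[Si](CC)(CC)CC
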